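(The numbers are made up; the rest is arithmetic.)

The solid reagent dissolves slowly, at no more than 0.0324 M min⁻¹, so the 0.325 M charged needs at least 10.0 min to go in, longer than the run of 4.0 min, and substrate and first product compete for each portion of partner that arrives.

    substrate + partner → first product + released group (k1 = 0.054 M⁻¹ s⁻¹)
    partner + first product → double product + released group (k2 = 0.30 M⁻¹ s⁻¹)
    solid reagent ⇌ partner, rate k3*(cs3 - [partner]) while solid is left; crystals form when [partner] > cs3 (cs3 = 0.15 M, k3 = 0.0036 s⁻¹)
    substrate + released group ⇌ idle adduct, settled at all times (K4 = 14 M⁻¹)
    scavenger + released group → scavenged by-product (k5 = 1.7 M⁻¹ s⁻¹)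

substrate 0.25 M; solid reagent 1.30 equiv; scavenger 1.00 equiv; time 4.0 min

- released group is meant together with its idle adduct
- solid, in amounts per volume of the solution: solid reagent
- at the start none of the solid reagent is in solution
- run time (flask): 4.0 min

1. conversion of substrate at 4.0 min
2. amount of first product at 4.0 min, in percent of the substrate charged
3. amount of double product at 4.0 min, in percent of the substrate charged
4. amount of first product if the flask were left three thousand times as long, in percent of the substrate charged

The partner concentration stands in both consumption rates and cancels from their ratio. The competition is therefore carried by the selectivity factor S, the rate constant of the second step over that of the first. It says how many times faster a molecule of first product takes partner than a molecule of substrate at equal concentration. With x the fraction of substrate unreacted and y the fraction present as first product, and idle adduct neglected, y = (x − x^S)/(S − 1). This peaks at x_p. In common logarithms (lg):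

S = 0.30 M⁻¹ s⁻¹ / 0.054 M⁻¹ s⁻¹ = 5.56, lg S = 0.745

lg x_p = −lg S/(S − 1) = −0.163, x_p = 68.6%

lg y_p = S · lg x_p = −0.908, y_p = 12.4%

The peak costs 50.4% of the charge in partner, and dissolving delivers at most 51.8% in the run, so my reckoning puts first product just under y_p at 4.0 min.

When the partner charge e is consumed, the same rule gives

y_∞ = (2 − e)/(2S − 1) = 6.92%

One number is not enough here. Released group exceeds scavenger by 0.300 equiv, and K times the starting substrate is 3.5, above unity, so my y_∞ is high.

The forecast gives 24.4%, 11.5%, 11.3% and 4.8%, the last lower than my y_∞; in its words, the adduct “tilts the competition further toward the second step”.

The simulation gives 25.0%, 11.7%, 11.7% and 4.99%.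

At 1.94 min this flask still makes first product 2.12 times as fast as it uses it up, each step taken net, and at the asked time it reads 11.7%, under y_p. At 40.0 min this flask holds 12.4% as idle adduct, and its long-run 4.99% stands below y_∞.

The neighbour charged with 0.250 equiv of scavenger has the same S, so y_p is again 12.4%. It reads 11.1% at conversion 32.6%, under that peak, with 9.85% as idle adduct.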